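**Retrosynthetic overview**
- The C4–OMe group of the phenolic ring (ring B) is installed last, by para-bromination and Cu-catalysed methoxylation of a 6-aryloxythymol.
- Ring B is not taken from an arene: the phenol comes from dehydrogenative aromatisation of a 2-aryloxy-6-isopropyl-3-methylcyclohex-2-enone.
- That cyclohexenone comes from an intramolecular aldol condensation and Krapcho decarboxylation of a keto diester-type Michael adduct (Robinson annulation logic).
- The key C–C bond is the intermolecular Michael addition of a γ-aryloxy-α-isopropyl β-keto ester to methyl vinyl ketone; the β-keto ester comes from a crossed Claisen condensation of an aryloxyacetate with methyl isovalerate.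
- The diaryl ether oxygen therefore stems from a simple Williamson alkylation of 4-methoxythymol (from thymol by bromination/methoxylation). Ring A is carried in intact from thymol; ring B is built and aromatised afterwards.

Assumption: the target has no stereocentre, so no enantioselective step is needed; chiral intermediates are used as racemates because their stereocentres disappear on aromatisation.
Notation: ArO = 2-isopropyl-4-methoxy-5-methylphenoxy.

**Step 1**
Reactants: 1 thymol (2-isopropyl-5-methylphenol)
Product: 2 4-bromo-2-isopropyl-5-methylphenol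
Conditions: NBS (1.0 equiv), MeCN, 0 °C → rt
Reagents that add atoms: N-bromosuccinimide, O=C1CCC(=O)N1Br
Why: Electrophilic aromatic bromination, in which the hydroxyl group directs to the open para position to give 4-bromothymol.

**Step 2**
Reactants: 2 4-bromo-2-isopropyl-5-methylphenol
Product: 3 2-isopropyl-4-methoxy-5-methylphenol
Conditions: NaOMe (5 equiv, 25% in MeOH), CuI (20 mol%), DMF, 110 °C, N2; then 1 M HCl
Reagents that add atoms: sodium methoxide, [Na+].[O-]C
Why: Ullmann-type Cu(I)-catalysed methoxylation is an ipso substitution of bromide, so the regiochemistry is fixed, and the free phenol is tolerated as its phenoxide.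

**Step 3**
Reactants: 3 2-isopropyl-4-methoxy-5-methylphenol; 4 methyl bromoacetate
Product: 5 methyl 2-(ArO)acetate
Conditions: K2CO3 (2 equiv), acetone, reflux, N2
Reagents that add atoms: none
Why: Williamson ether synthesis (SN2 of the phenoxide on an α-halo ester), which forms the future diaryl ether C–O bond without any hindered aryl–O coupling.

**Step 4**
Reactants: 5 methyl 2-(ArO)acetate; 6 methyl 3-methylbutanoate (methyl isovalerate)
Product: 8 methyl 4-(ArO)-2-isopropyl-3-oxobutanoate (racemic), via lithium enolate 7 (not isolated)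
Conditions: 6 (2.2 equiv), LDA (2.2 equiv, commercial solution), THF, −78 °C; then 5, −78 → 0 °C; 1 M HCl
Reagents that add atoms: none
Why: Crossed Claisen condensation, in which the preformed lithium enolate of the β-branched ester adds to the more electrophilic α-aryloxy ester and the second equivalent of enolate deprotonates the β-keto ester as it forms; the new stereocentre is racemic and is destroyed later.

**Step 5 (key step)**
Reactants: 8 methyl 4-(ArO)-2-isopropyl-3-oxobutanoate; 9 methyl vinyl ketone (but-3-en-2-one)
Product: 10 methyl 2-[2-(ArO)acetyl]-2-isopropyl-5-oxohexanoate (racemic)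
Conditions: 9 (2 equiv), DBU (20 mol%), MeCN, rt → 40 °C
Reagents that add atoms: none
Why: Intermolecular Michael addition, in which DBU ionises only the doubly activated C–H of 8 and the soft enolate adds 1,4 to the enone (first half of a Robinson annulation, as in the classical piperitone synthesis from α-isopropylacetoacetate); the quaternary stereocentre is racemic and vanishes on aromatisation.

**Step 6**
Reactants: 10 methyl 2-[2-(ArO)acetyl]-2-isopropyl-5-oxohexanoate
Product: 12 methyl 3-(ArO)-1-isopropyl-4-methyl-2-oxocyclohex-3-ene-1-carboxylate (racemic), via aldol adduct 11 (not isolated)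
Conditions: t-BuOK (0.3 equiv), t-BuOH/THF, 0 °C → rt
Reagents that add atoms: none
Why: Intramolecular aldol condensation, in which the acidic ArOCH2 carbon attacks the unhindered methyl ketone to close the six-membered ring (closure onto the ketone next to the quaternary carbon is sterically disfavoured) and E1cB loss of water gives the enone; the catalytic, non-nucleophilic base in a protic medium avoids retro-Claisen cleavage and Dieckmann-type acylation.

**Step 7**
Reactants: 12 methyl 3-(ArO)-1-isopropyl-4-methyl-2-oxocyclohex-3-ene-1-carboxylate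
Product: 14 2-(ArO)-6-isopropyl-3-methylcyclohex-2-en-1-one (racemic), via lithium carboxylate 13 (not isolated)
Conditions: LiCl (3 equiv), H2O (2 equiv), DMSO, 150 °C
Reagents that add atoms: none
Why: Krapcho dealkoxycarbonylation (chloride SN2 demethylation, then decarboxylation of the β-keto carboxylate and protonation) works under near-neutral conditions, so the non-enolisable β-keto ester is not opened by retro-Claisen attack; the new stereocentre is racemic.

**Step 8**
Reactants: 14 2-(ArO)-6-isopropyl-3-methylcyclohex-2-en-1-one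
Product: 16 2-(ArO)-6-isopropyl-3-methylphenol, via dienone tautomer 15 (not isolated)
Conditions: Pd(TFA)2 (5 mol%), 2-(dimethylamino)pyridine (10 mol%), TsOH·H2O (20 mol%), O2 (1 atm), DMSO, 80 °C
Reagents that add atoms: none
Why: Pd(II)-catalysed aerobic dehydrogenation (Stahl-type aromatisation), in which α′-palladation and β-hydride elimination give dienone 15 that tautomerises irreversibly to the phenol; the last stereocentre is removed and the aryl ethers are inert.

**Step 9**
Reactants: 16 2-(ArO)-6-isopropyl-3-methylphenol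
Product: 17 4-bromo-2-(ArO)-6-isopropyl-3-methylphenol
Conditions: NBS (1.0 equiv), MeCN, −20 → 0 °C
Reagents that add atoms: N-bromosuccinimide, O=C1CCC(=O)N1Br
Why: Electrophilic aromatic bromination, in which the free phenol ring is far more activated than the aryl ether ring and both of its ortho positions are blocked, so one equivalent of NBS at low temperature reacts para to the hydroxyl group.

**Step 10**
Reactants: 17 4-bromo-2-(ArO)-6-isopropyl-3-methylphenol
Product: 18 6-isopropyl-2-(2-isopropyl-4-methoxy-5-methylphenoxy)-4-methoxy-3-methylphenol (target)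
Conditions: NaOMe (6 equiv, 25% in MeOH), CuI (30 mol%), DMF, 110 °C, N2; then 1 M HCl
Reagents that add atoms: sodium methoxide, [Na+].[O-]C
Why: Ullmann-type Cu(I)-catalysed methoxylation replaces bromide ipso, so the methoxy group ends up exactly para to the hindered hydroxyl group, and the diaryl ether and free phenol survive.

**Compound list**
1 | thymol (2-isopropyl-5-methylphenol) | Cc1ccc(C(C)C)c(O)c1 | starting material
2 | 4-bromo-2-isopropyl-5-methylphenol | Cc1cc(O)c(C(C)C)cc1Br | intermediate
3 | 2-isopropyl-4-methoxy-5-methylphenol | COc1cc(C(C)C)c(O)cc1C | intermediate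
4 | methyl bromoacetate | COC(=O)CBr | starting material
5 | methyl 2-(2-isopropyl-4-methoxy-5-methylphenoxy)acetate | COC(=O)COc1cc(C)c(OC)cc1C(C)C | intermediate
6 | methyl 3-methylbutanoate (methyl isovalerate) | COC(=O)CC(C)C | starting material
7 | lithium 1-methoxy-3-methylbut-1-en-1-olate (lithium enolate of 6) | [Li]OC(OC)=CC(C)C | intermediate
8 | methyl 2-isopropyl-4-(2-isopropyl-4-methoxy-5-methylphenoxy)-3-oxobutanoate (racemic) | COC(=O)C(C(C)C)C(=O)COc1cc(C)c(OC)cc1C(C)C | intermediate
9 | methyl vinyl ketone (but-3-en-2-one) | CC(=O)C=C | starting material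
10 | methyl 2-isopropyl-2-[2-(2-isopropyl-4-methoxy-5-methylphenoxy)acetyl]-5-oxohexanoate (racemic) | COC(=O)C(C(C)C)(CCC(C)=O)C(=O)COc1cc(C)c(OC)cc1C(C)C | intermediate
11 | methyl 4-hydroxy-1-isopropyl-3-(2-isopropyl-4-methoxy-5-methylphenoxy)-4-methyl-2-oxocyclohexane-1-carboxylate (racemic diastereomer mixture) | COC(=O)C1(C(C)C)CCC(C)(O)C(Oc2cc(C)c(OC)cc2C(C)C)C1=O | intermediate
12 | methyl 1-isopropyl-3-(2-isopropyl-4-methoxy-5-methylphenoxy)-4-methyl-2-oxocyclohex-3-ene-1-carboxylate (racemic) | COC(=O)C1(C(C)C)CCC(C)=C(Oc2cc(C)c(OC)cc2C(C)C)C1=O | intermediate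
13 | lithium 1-isopropyl-3-(2-isopropyl-4-methoxy-5-methylphenoxy)-4-methyl-2-oxocyclohex-3-ene-1-carboxylate (racemic) | [Li]OC(=O)C1(C(C)C)CCC(C)=C(Oc2cc(C)c(OC)cc2C(C)C)C1=O | intermediate
14 | 6-isopropyl-2-(2-isopropyl-4-methoxy-5-methylphenoxy)-3-methylcyclohex-2-en-1-one (racemic) | CC1=C(Oc2cc(C)c(OC)cc2C(C)C)C(=O)C(C(C)C)CC1 | intermediate
15 | 6-isopropyl-2-(2-isopropyl-4-methoxy-5-methylphenoxy)-3-methylcyclohexa-2,5-dien-1-one | CC1=C(Oc2cc(C)c(OC)cc2C(C)C)C(=O)C(C(C)C)=CC1 | intermediate
16 | 6-isopropyl-2-(2-isopropyl-4-methoxy-5-methylphenoxy)-3-methylphenol | Cc1ccc(C(C)C)c(O)c1Oc1cc(C)c(OC)cc1C(C)C | intermediate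
17 | 4-bromo-6-isopropyl-2-(2-isopropyl-4-methoxy-5-methylphenoxy)-3-methylphenol | Cc1c(Br)cc(C(C)C)c(O)c1Oc1cc(C)c(OC)cc1C(C)C | intermediate
18 | 6-isopropyl-2-(2-isopropyl-4-methoxy-5-methylphenoxy)-4-methoxy-3-methylphenol | COc1cc(C(C)C)c(Oc2c(C)c(OC)cc(C(C)C)c2O)cc1C | target

**Totals and risks**
Total step count: 10. Longest linear sequence: 10 steps (1 → 18).

Most likely to fail, first: step 5 (Michael addition forming a congested quaternary carbon next to an isopropyl group; it may be slow or reversible). The fallback sets out from 8 and comes back at 10. Instead of the reversible conjugate addition, 8 is C-alkylated irreversibly with 2-(2-bromoethyl)-2-methyl-1,3-dioxolane (CC1(CCBr)OCCO1; Cs2CO3, cat. NaI, DMF, 50 °C) to give methyl 2-isopropyl-2-[2-(2-isopropyl-4-methoxy-5-methylphenoxy)acetyl]-4-(2-methyl-1,3-dioxolan-2-yl)butanoate F1. The dioxolane is then hydrolysed (1 M HCl, THF, rt) to 10.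

Second: step 8 (catalytic dehydrogenation at a hindered α′-methine in the presence of an electron-rich aryl ether). The fallback sets out from 14 and comes back at 16 by a stoichiometric selenoxide elimination. Kinetic deprotonation with LDA (THF, −78 °C) gives lithium 2-isopropyl-6-(2-isopropyl-4-methoxy-5-methylphenoxy)-5-methylcyclohexa-1,5-dien-1-olate F2. Trapping with PhSeBr gives 6-isopropyl-2-(2-isopropyl-4-methoxy-5-methylphenoxy)-3-methyl-6-(phenylselanyl)cyclohex-2-en-1-one F3. Oxidation with H2O2/pyridine (CH2Cl2, 0 °C → rt) gives 6-isopropyl-2-(2-isopropyl-4-methoxy-5-methylphenoxy)-3-methyl-6-(phenylseleninyl)cyclohex-2-en-1-one F4, whose syn-elimination delivers dienone 15 and, by tautomerisation, 16. Any exocyclic isopropylidene isomer is isomerised to 16 by brief treatment with catalytic TsOH.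

Third: step 10 (Cu-catalysed methoxylation of a very electron-rich, hindered bromophenoxide; hydrodebromination may compete). The fallback sets out from 16, bypasses 17 and comes back at 18 by a quinone route. Oxidation of 16 with O2 and catalytic salcomine (MeCN, rt) gives 2-isopropyl-6-(2-isopropyl-4-methoxy-5-methylphenoxy)-5-methylcyclohexa-2,5-diene-1,4-dione F5. Reduction with Na2S2O4 (EtOAc/H2O) gives 2-isopropyl-6-(2-isopropyl-4-methoxy-5-methylphenoxy)-5-methylbenzene-1,4-diol F6. Mono-methylation with MeI (1.05 equiv) and K2CO3 in acetone at rt should take place at the less hindered 4-hydroxyl (flanked by methyl and hydrogen), not at the 1-hydroxyl (flanked by isopropyl and aryloxy), giving 18.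

**Further compounds**
F1 | step 5 | methyl 2-isopropyl-2-[2-(2-isopropyl-4-methoxy-5-methylphenoxy)acetyl]-4-(2-methyl-1,3-dioxolan-2-yl)butanoate (racemic) | COC(=O)C(C(C)C)(CCC1(C)OCCO1)C(=O)COc2cc(C)c(OC)cc2C(C)C
F2 | step 8 | lithium 2-isopropyl-6-(2-isopropyl-4-methoxy-5-methylphenoxy)-5-methylcyclohexa-1,5-dien-1-olate | [Li]OC1=C(C(C)C)CCC(C)=C1Oc2cc(C)c(OC)cc2C(C)C
F3 | step 8 | 6-isopropyl-2-(2-isopropyl-4-methoxy-5-methylphenoxy)-3-methyl-6-(phenylselanyl)cyclohex-2-en-1-one (racemic) | CC1=C(Oc2cc(C)c(OC)cc2C(C)C)C(=O)C(C(C)C)([Se]c2ccccc2)CC1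
F4 | step 8 | 6-isopropyl-2-(2-isopropyl-4-methoxy-5-methylphenoxy)-3-methyl-6-(phenylseleninyl)cyclohex-2-en-1-one (racemic diastereomer mixture) | CC1=C(Oc2cc(C)c(OC)cc2C(C)C)C(=O)C(C(C)C)([Se](=O)c2ccccc2)CC1
F5 | step 10 | 2-isopropyl-6-(2-isopropyl-4-methoxy-5-methylphenoxy)-5-methylcyclohexa-2,5-diene-1,4-dione | CC1=C(Oc2cc(C)c(OC)cc2C(C)C)C(=O)C(C(C)C)=CC1=O
F6 | step 10 | 2-isopropyl-6-(2-isopropyl-4-methoxy-5-methylphenoxy)-5-methylbenzene-1,4-diol | Cc1c(O)cc(C(C)C)c(O)c1Oc1cc(C)c(OC)cc1C(C)C
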